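## The problem

Compound 20 is a depside: ring A is a benzoic acid with heptyl at C2, methoxy at C6 and, at C4, an oxygen acylated by ring B, a 2,4-dimethoxy-6-pentylbenzoyl group. It has no stereocentre and no double-bond geometry, so the task is purely regiochemical: four substituents in fixed positions on each of two benzene rings. Four phenolic oxygens must be told apart: three end as methyl ethers, while O4 of ring A, on the same resorcinol unit as the methylated O6, has to be free when the halves are joined. The inter-ring aryl ester is an acyl donor towards hydroxide, alkoxide and amines, so the ring A acid, shielded by two ortho groups, cannot be unmasked by saponification and needs a protecting group that leaves under neutral conditions. Joining the halves in the classical way asks a 2,6-disubstituted benzoic acid to acylate a phenol, a slow reaction at a carbonyl screened on both sides. The opening lies in a pattern shared by both rings: the carboxyl-bearing C1 is flanked by an alkyl-bearing and a methoxy-bearing carbon, and a second oxygen stands para to C1. In ring B, C1 and C6 with their substituents are C2 and C3 of an oct-2-ynoate, and C2(OMe)–C3–C4(O)–C5 is a butadiene with two oxygens on one terminus and one on C3; a [4+2] cycloaddition followed by loss of one alkoxy group therefore gives the arene with the two oxygens already different. Ring A is the same pattern with a heptyl chain, so one diene can serve twice.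

## Retrosynthesis

**20 ⇒ 19.** The last bond cut is the O–CH2Ph bond of a protecting group on the ring A carboxyl. A methyl or ethyl ester is excluded, because hydroxide strong enough to open a di-ortho-substituted benzoate would cleave the depside link first. The benzyl ester 19 falls to hydrogen on palladium without acid, base or nucleophile, and on the way it meets nothing harsher than heat, carbonate and dilute acid. The forward reaction only has to leave the aryl ester and the arenes untouched.

**19 ⇒ 18.** The methyl–O bond at C4 of ring B is cut next, because the ring-forming step delivers exactly this oxygen as a phenol and the ortho oxygen already as its methyl ether. Phenol 18 is the only acidic OH in the molecule, so the methylation needs no selectivity, only a base that is not a nucleophile towards the two esters.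

**18 ⇒ 15 + 6.** Ring B is taken apart at C1–C2 and C5–C6 into the aryl ynoate 15 and the diene 6. The neighbouring cut, the ester C–O bond between the rings, would lead to a 2,6-disubstituted benzoic acid whose screened carbonyl must be forced onto a phenol. The cycloaddition cut moves the acylation to the stage of an unhindered alkynoic acid and builds the hindered benzoate around an ester that already exists. Precursor 15 has one ring fewer and a linear C8 acyl group. The forward reaction must be regioselective (ketal carbon of 6 to the α-carbon of the ynoate), must aromatize through cycloadduct 16 and silyl ether 17 by loss of methanol, and must spare both esters.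

**15 ⇒ 13 + 14.** The ester C–O bond between O4 of ring A and the ynoyl carbon is cut to phenol 13 and oct-2-ynoic acid 14. The phenol has no ortho substituent and the acid has nothing beside its carbonyl, so carbodiimide coupling suffices. The one demand is that the triple bond is not attacked by the nucleophilic catalyst.

**13 ⇒ 10 + 6.** Ring A has the substitution pattern of ring B and is cut the same way, at C1–C6 and C2–C3, into benzyl dec-2-ynoate 10 and a second equivalent of 6 (through cycloadduct 11 and silyl ether 12). Building ring A from a cyclohexane-1,3-dione instead gives a resorcylate with two free hydroxyls and then costs three steps to tell them apart. Here O4 arrives free and O6 methylated, which is what 15 requires. This step also rehearses the key step on the simpler alkyl ester.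

**10 ⇒ 7 + 8.** The bond between the alkyne and the carboxyl carbon is cut to non-1-yne 7 and benzyl chloroformate 8. Acylation of the acetylide 9 installs the carboxyl carbon and its protecting group together.

**6 ⇒ 5 ⇒ 4 ⇒ 1 + 2.** Diene 6 is the silyl enol ether of ketone 5, whose ketene acetal comes from the dichlorovinyl ketone 4 by double substitution with methoxide. Ketone 4 is the acylation product of 1,1-dichloroethene 2 with acetyl chloride 1 after loss of HCl from the trichloro ketone 3. These three steps from bulk chemicals serve both rings.

## Roads not taken

Alternative 1: Ring A (numbered as in 20) could be cut at C1–C2 and C5–C6 instead.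
- Forward key step: dibenzyl malonate A2 adds in Michael fashion to (E)-undec-3-en-2-one A1, and the methyl ketone enolate closes onto one malonate ester. This gives the cyclohexane-1,3-dione A3 (racemic, trans; both stereocentres vanish later).
- Continuation: dehydrogenation would give benzyl 2-heptyl-4,6-dihydroxybenzoate A4. Protection of O4, methylation of the hydrogen-bonded O6 and deprotection would then reach 13.
- Merits: cheap reagents, enolate chemistry that scales, no moisture-sensitive diene, and the heptyl/carboxyl relationship fixed by the Michael step.
- Weak points: the ring arrives below the aromatic oxidation level and with two undifferentiated oxygens, so about six steps are spent where the present route spends two. The aromatization of such a β-keto ester is the least dependable step. The plan is also silent on ring B and the inter-ring ester, which would still need the hindered acid coupling.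
- Comparison: in robustness per step this road is at least equal and probably better. The chosen plan sets against it the step count (13 in two steps from 7), the built-in distinction of O4 from O6, and one reagent, 6, that makes both rings.

Alternative 2: Ring A is decorated instead of built. The bonds cut are C2–heptyl and C1–carboxyl carbon, on the aryl iodide A5 in which ring B is already attached as its ester.
- Forward key step: with Pd(OAc)2 and norbornene A8, zerovalent palladium adds oxidatively to A5, and carbopalladation of A8 with ortho C–H palladation gives a palladacycle. 1-Iodoheptane A6 alkylates the free ortho position; extrusion of A8 and Heck coupling with tert-butyl acrylate A7 at the ipso carbon give cinnamate A9.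
- Merits: three components are joined in one step on a purchased ring, the methoxy group supplies the ortho substituent such reactions need, and convergence is high.
- Weak points: the ipso carbon ends as a three-carbon acrylate, so two carbons must be removed again (ozonolysis, then oxidation of a di-ortho-substituted aldehyde) in the presence of two electron-rich arenes. The depside ester must survive carbonate base at elevated temperature for hours. A5 also presupposes the ring B acid and its hindered esterification.
- Comparison: this road is better in convergence and closes no ring. The chosen plan sets against it that every carbon introduced stays at its final oxidation level, that the depside never meets base and heat together, and that ring B is made, not assumed.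

Alternative 3: Ring B is cut at the inter-ring ester C–O bond and at C1–C6 at once.
- Forward key step: heating the diketo-dioxinone A10 releases the acylketene A11 by retro-[4+2] fragmentation. Phenol 13 traps it as the aryl 3,5,7-trioxododecanoate A12, which folds by aldol addition of C2 to the C7 ketone and dehydration to resorcylate A13.
- Merits: the step mirrors polyketide folding, forms ester and ring in one flask, avoids the hindered acid and any cycloaddition regiochemistry, and uses the same phenol 13.
- Weak points: A10 needs several steps of dioxinone enolate acylation. A12 can also close by Claisen attack of C6 on the ester carbonyl or by lactonization to a pyranone, and both expel the aryloxide, a good leaving group. A13 carries two free hydroxyls, so the hydrogen-bonded O2 must be methylated under more forcing basic conditions than O4 alone.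
- Comparison: in bonds formed by the key step this road is better (one C–O bond, one C–C bond and a ring against two C–C bonds and a ring), and the steps after it are equal in number. The chosen plan sets against it a dienophile one step from a commercial acid, a diene three steps from bulk chemicals and used twice, and an O2 that is a methyl ether from the outset.

Key step: step 7

Assumption: 20 has no stereogenic element, so no stereocontrol is planned; compounds 1, 2, 7, 8 and 14 are taken as purchasable.

## Route

Step 1
Reactants: 1 acetyl chloride; 2 1,1-dichloroethene
Product: 4 4,4-dichlorobut-3-en-2-one, via 4,4,4-trichlorobutan-2-one 3 (not isolated)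
Conditions: AlCl3, CH2Cl2, 0 °C → rt; ice/aq. HCl; distillation (−HCl)
Reagents that add atoms: none
Why: Friedel–Crafts-type acylation of an alkene: the acylium ion adds to the CH2 terminus of 2, chloride capture gives 3, and 3 loses HCl on distillation to the conjugated dichlorovinyl ketone 4.

Step 2
Reactants: 4 4,4-dichlorobut-3-en-2-one
Product: 5 4,4-dimethoxybut-3-en-2-one
Conditions: NaOMe (2.1 equiv), MeOH, 0 °C → rt
Reagents that add atoms: sodium methoxide, [Na+].[O-]C
Why: Two successive conjugate addition–elimination reactions of methoxide at the β-carbon of the enone replace both vinylic chlorides and give the ketene acetal 5.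

Step 3
Reactants: 5 4,4-dimethoxybut-3-en-2-one
Product: 6 1,1-dimethoxy-3-(trimethylsilyloxy)buta-1,3-diene
Conditions: TMSCl, Et3N, ZnCl2 (cat.), toluene, 40 °C; filtration under N2, distillation
Reagents that add atoms: chlorotrimethylsilane, C[Si](C)(C)Cl
Why: Silyl enol ether formation by soft enolization; the methyl group is the only enolizable position of 5, so the cross-conjugated 3-silyloxy diene is the only possible regioisomer.

Step 4
Reactants: 7 non-1-yne; 8 benzyl chloroformate
Product: 10 benzyl dec-2-ynoate, via lithium non-1-yn-1-ide 9 (not isolated)
Conditions: n-BuLi, THF, −78 °C; then cannulated into 8 (1.3 equiv), THF, −78 → 0 °C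
Reagents that add atoms: none
Why: Deprotonation of the terminal alkyne and C-acylation of the lithium acetylide with a chloroformate; inverse addition into excess 8 at low temperature suppresses a second addition to the ynoate.

Step 5
Reactants: 10 benzyl dec-2-ynoate; 6 1,1-dimethoxy-3-(trimethylsilyloxy)buta-1,3-diene
Product: 13 benzyl 2-heptyl-4-hydroxy-6-methoxybenzoate, via cyclohexa-1,4-diene cycloadduct 11 (not isolated), via aryl trimethylsilyl ether 12 (not isolated)
Conditions: 6 (2.5 equiv, in portions), toluene, 110 °C, sealed tube; then 1 M HCl, THF, rt
Reagents that add atoms: none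
Why: Diels–Alder cycloaddition with aromatization by elimination, known for 1,1-dialkoxy-3-silyloxybutadienes and acetylenic esters; the CH2 terminus of 6 bonds to the heptyl-bearing β-carbon, 11 loses methanol to 12, and dilute acid cleaves the silyl ether, so O4 is free and O6 methylated.

Step 6
Reactants: 13 benzyl 2-heptyl-4-hydroxy-6-methoxybenzoate; 14 oct-2-ynoic acid
Product: 15 benzyl 2-heptyl-6-methoxy-4-(oct-2-ynoyloxy)benzoate
Conditions: DCC, DMAP (5 mol %), CH2Cl2, −20 → 0 °C
Reagents that add atoms: none
Why: Steglich esterification; the phenol of 13 has no ortho substituent and the acid is unhindered, and low temperature with little DMAP limits conjugate addition to the triple bond.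

Step 7
Reactants: 15 benzyl 2-heptyl-6-methoxy-4-(oct-2-ynoyloxy)benzoate; 6 1,1-dimethoxy-3-(trimethylsilyloxy)buta-1,3-diene
Product: 18 benzyl 2-heptyl-4-(4-hydroxy-2-methoxy-6-pentylbenzoyloxy)-6-methoxybenzoate, via cyclohexa-1,4-diene cycloadduct 16 (not isolated), via aryl trimethylsilyl ether 17 (not isolated)
Conditions: 6 (3 equiv, in portions), toluene, 110 °C, sealed tube; then 0.5 M HCl, THF, 0 °C → rt
Reagents that add atoms: none
Why: Diels–Alder cycloaddition with aromatization by elimination, the reaction type by which 1,1-dialkoxy-3-silyloxybutadienes and acetylenic esters give 4-hydroxy-2-alkoxybenzoates, and the reaction already run in step 5 on the benzyl ynoate 10. The HOMO of 6 is largest at the unsubstituted CH2 terminus, towards which all three oxygen donors push electron density, and the LUMO of 15 is largest at the pentyl-bearing β-carbon; an asynchronous [4+2] transition state (at the limit, Michael addition followed by closure of the allenolate onto the dimethoxy-stabilized cationic carbon) therefore forms C5–C6 ahead of C1–C2 and gives the cyclohexa-1,4-diene 16. Ring B thus closes as a six-membered carbocycle in an intermolecular [4+2] mode, with no tether or ring-size constraint. Cycloadduct 16 holds a ketal carbon opposite a doubly allylic CH2 and loses methanol at the reaction temperature to give the aromatic silyl ether 17, which dilute acid cleaves to phenol 18; only the ketal carbon can eliminate, which is why C2 keeps one methoxy group and C4 appears as OH. No stereocentre is created, since the only sp3 ring carbons of 16 are CH2 and C(OMe)2. The selectivity needed is regioselectivity, secured by the polarization just described, and chemoselectivity for the triple bond over the two ester carbonyls, secured by the absence of any Lewis acid and by the two ortho groups that screen the benzyl ester. The aryloxy oxygen of 15 shares its lone pair with ring A and donates less into the ynoate carbonyl than the benzyloxy oxygen of 10, so 15 should be the better dienophile of the two.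

Step 8
Reactants: 18 benzyl 2-heptyl-4-(4-hydroxy-2-methoxy-6-pentylbenzoyloxy)-6-methoxybenzoate
Product: 19 benzyl 4-(2,4-dimethoxy-6-pentylbenzoyloxy)-2-heptyl-6-methoxybenzoate
Conditions: MeI, K2CO3, acetone, rt
Reagents that add atoms: iodomethane, CI
Why: Williamson O-methylation of the only phenol; carbonate in acetone offers no nucleophile for the doubly ortho-substituted depside ester or the benzyl ester.

Step 9
Reactants: 19 benzyl 4-(2,4-dimethoxy-6-pentylbenzoyloxy)-2-heptyl-6-methoxybenzoate
Product: 20 4-(2,4-dimethoxy-6-pentylbenzoyloxy)-2-heptyl-6-methoxybenzoic acid
Conditions: H2 (1 atm), 10% Pd/C, EtOAc, rt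
Reagents that add atoms: none
Why: Catalytic hydrogenolysis of the benzyl ester under neutral conditions; the aryl ester, the methyl ethers and both arenes are inert, and no reducible multiple bond remains.

## Compound list

1 | acetyl chloride | CC(=O)Cl | starting material
2 | 1,1-dichloroethene | C=C(Cl)Cl | starting material
3 | 4,4,4-trichlorobutan-2-one | CC(=O)CC(Cl)(Cl)Cl | intermediate
4 | 4,4-dichlorobut-3-en-2-one | CC(=O)C=C(Cl)Cl | intermediate
5 | 4,4-dimethoxybut-3-en-2-one | CC(=O)C=C(OC)OC | intermediate
6 | 1,1-dimethoxy-3-(trimethylsilyloxy)buta-1,3-diene | COC(OC)=CC(=C)O[Si](C)(C)C | intermediate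
7 | non-1-yne | CCCCCCCC#C | starting material
8 | benzyl chloroformate | O=C(Cl)OCc1ccccc1 | starting material
9 | lithium non-1-yn-1-ide | [Li+].[C-]#CCCCCCCC | intermediate
10 | benzyl dec-2-ynoate | CCCCCCCC#CC(=O)OCc1ccccc1 | intermediate
11 | benzyl 2-heptyl-6,6-dimethoxy-4-(trimethylsilyloxy)cyclohexa-1,4-diene-1-carboxylate | CCCCCCCC1=C(C(=O)OCc2ccccc2)C(OC)(OC)C=C(O[Si](C)(C)C)C1 | intermediate
12 | benzyl 2-heptyl-6-methoxy-4-(trimethylsilyloxy)benzoate | CCCCCCCc1cc(O[Si](C)(C)C)cc(OC)c1C(=O)OCc1ccccc1 | intermediate
13 | benzyl 2-heptyl-4-hydroxy-6-methoxybenzoate | CCCCCCCc1cc(O)cc(OC)c1C(=O)OCc1ccccc1 | intermediate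
14 | oct-2-ynoic acid | CCCCCC#CC(=O)O | starting material
15 | benzyl 2-heptyl-6-methoxy-4-(oct-2-ynoyloxy)benzoate | CCCCCC#CC(=O)Oc1cc(CCCCCCC)c(C(=O)OCc2ccccc2)c(OC)c1 | intermediate
16 | benzyl 4-{[6,6-dimethoxy-2-pentyl-4-(trimethylsilyloxy)cyclohexa-1,4-diene-1-carbonyl]oxy}-2-heptyl-6-methoxybenzoate | CCCCCCCc1cc(OC(=O)C2=C(CCCCC)CC(O[Si](C)(C)C)=CC2(OC)OC)cc(OC)c1C(=O)OCc1ccccc1 | intermediate
17 | benzyl 2-heptyl-6-methoxy-4-[2-methoxy-6-pentyl-4-(trimethylsilyloxy)benzoyloxy]benzoate | CCCCCCCc1cc(OC(=O)c2c(CCCCC)cc(O[Si](C)(C)C)cc2OC)cc(OC)c1C(=O)OCc1ccccc1 | intermediate
18 | benzyl 2-heptyl-4-(4-hydroxy-2-methoxy-6-pentylbenzoyloxy)-6-methoxybenzoate | CCCCCCCc1cc(OC(=O)c2c(CCCCC)cc(O)cc2OC)cc(OC)c1C(=O)OCc1ccccc1 | intermediate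
19 | benzyl 4-(2,4-dimethoxy-6-pentylbenzoyloxy)-2-heptyl-6-methoxybenzoate | CCCCCCCc1cc(OC(=O)c2c(CCCCC)cc(OC)cc2OC)cc(OC)c1C(=O)OCc1ccccc1 | intermediate
20 | 4-(2,4-dimethoxy-6-pentylbenzoyloxy)-2-heptyl-6-methoxybenzoic acid | CCCCCCCc1cc(OC(=O)c2c(CCCCC)cc(OC)cc2OC)cc(OC)c1C(=O)O | target

## Step count and risks

Total: 9 steps. Longest linear sequence: 8 steps (1, 2, 3, 5, 6, 7, 8, 9, from acetyl chloride); the branch from non-1-yne joins at step 5.

**Step 7 (key step).**
- Risk: the cycloaddition may be slower than the thermal decay and oligomerization of the diene. The activated aryl ynoate may also transfer its acyl group to the methanol released on aromatization or to desilylated diene, which would cut the molecule at the inter-ring ester. Excess 6 consumes methanol but also adds nucleophilic species.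
- Fallback: the ring is built on a simple ester and the depside bond is made afterwards. It sets out from 14 and 6 and returns at 19.
- Sequence: 14 is benzylated (BnBr, K2CO3, DMF) to benzyl oct-2-ynoate F1. Heated with 6 as in step 5, F1 gives the cycloadduct benzyl 6,6-dimethoxy-2-pentyl-4-(trimethylsilyloxy)cyclohexa-1,4-diene-1-carboxylate F2, which loses methanol to benzyl 2-methoxy-6-pentyl-4-(trimethylsilyloxy)benzoate F3. Dilute acid gives benzyl 4-hydroxy-2-methoxy-6-pentylbenzoate F4.
- Methylation (MeI, K2CO3, acetone) gives benzyl 2,4-dimethoxy-6-pentylbenzoate F5, and hydrogenolysis (H2, Pd/C) gives 2,4-dimethoxy-6-pentylbenzoic acid F6. Trifluoroacetic anhydride in toluene converts F6 into 2,4-dimethoxy-6-pentylbenzoic trifluoroacetic anhydride F7, which acylates phenol 13 to give 19.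
- The cycloaddition in this fallback is the one of step 5 with a chain two carbons shorter, so it carries no new risk.

**Step 5.**
- Risk: a β-alkyl ynoate with an alkyl ester is a sluggish dienophile, so the diene may decompose before it adds.
- Fallback: the isomeric allenoate, a more reactive dienophile with the same carbon mapping, replaces the ynoate. It sets out from 6 and returns at 13.
- Sequence: octanoyl chloride and Et3N generate hexylketene F8, which is trapped in a Wittig reaction by benzyl (triphenylphosphoranylidene)acetate to give racemic benzyl deca-2,3-dienoate F9. Cycloaddition of 6 across the α,β-double bond of F9 gives benzyl 2-heptylidene-6,6-dimethoxy-4-(trimethylsilyloxy)cyclohex-4-ene-1-carboxylate F10 (isomer mixture). Loss of methanol and migration of the exocyclic double bond into the ring lead to 12 and, after acid, 13.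

**Step 6.**
- Risk: DMAP or the phenoxide may add to the β-carbon of the activated ynoic acid, and the O-acylisourea may rearrange to an N-acylurea; both consume the acid without forming the ester.
- Fallback: carbodiimide activation under nucleophilic catalysis is replaced by a preformed acyl chloride. It sets out from 14 and returns at 15.
- Sequence: 14 with oxalyl chloride and catalytic DMF in CH2Cl2 gives oct-2-ynoyl chloride F11, which is added at −40 °C to 13 and the non-nucleophilic base i-Pr2NEt.

**Step 8.**
- Risk: the phenoxide of one molecule may attack the aryl ester of another, or the aroyl group may migrate, so that the depside is scrambled under the basic conditions.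
- Fallback: Mitsunobu methylation (MeOH, PPh3, diisopropyl azodicarboxylate, THF, 0 °C → rt) alkylates the phenol without any free phenoxide. It sets out from 18 and returns at 19 and makes no new compound.

## Further compounds

F1 | step 7 | benzyl oct-2-ynoate | CCCCCC#CC(=O)OCc1ccccc1
F2 | step 7 | benzyl 6,6-dimethoxy-2-pentyl-4-(trimethylsilyloxy)cyclohexa-1,4-diene-1-carboxylate | CCCCCC1=C(C(=O)OCc2ccccc2)C(OC)(OC)C=C(O[Si](C)(C)C)C1
F3 | step 7 | benzyl 2-methoxy-6-pentyl-4-(trimethylsilyloxy)benzoate | CCCCCc1cc(O[Si](C)(C)C)cc(OC)c1C(=O)OCc1ccccc1
F4 | step 7 | benzyl 4-hydroxy-2-methoxy-6-pentylbenzoate | CCCCCc1cc(O)cc(OC)c1C(=O)OCc1ccccc1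
F5 | step 7 | benzyl 2,4-dimethoxy-6-pentylbenzoate | CCCCCc1cc(OC)cc(OC)c1C(=O)OCc1ccccc1
F6 | step 7 | 2,4-dimethoxy-6-pentylbenzoic acid | CCCCCc1cc(OC)cc(OC)c1C(=O)O
F7 | step 7 | 2,4-dimethoxy-6-pentylbenzoic trifluoroacetic anhydride | CCCCCc1cc(OC)cc(OC)c1C(=O)OC(=O)C(F)(F)F
F8 | step 5 | hexylketene (oct-1-en-1-one) | CCCCCCC=C=O
F9 | step 5 | benzyl deca-2,3-dienoate (racemic) | CCCCCCC=C=CC(=O)OCc1ccccc1
F10 | step 5 | benzyl 2-heptylidene-6,6-dimethoxy-4-(trimethylsilyloxy)cyclohex-4-ene-1-carboxylate (isomer mixture) | CCCCCCC=C1CC(O[Si](C)(C)C)=CC(OC)(OC)C1C(=O)OCc1ccccc1
F11 | step 6 | oct-2-ynoyl chloride | CCCCCC#CC(=O)Cl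
F0 | step 8 | none | none
A1 | alternative 1 | (E)-undec-3-en-2-one | CCCCCCC/C=C/C(C)=O
A2 | alternative 1 | dibenzyl malonate | O=C(CC(=O)OCc1ccccc1)OCc1ccccc1
A3 | alternative 1 | benzyl trans-6-heptyl-2,4-dioxocyclohexane-1-carboxylate (racemic, one enantiomer drawn) | CCCCCCC[C@@H]1CC(=O)CC(=O)[C@H]1C(=O)OCc1ccccc1
A4 | alternative 1 | benzyl 2-heptyl-4,6-dihydroxybenzoate | CCCCCCCc1cc(O)cc(O)c1C(=O)OCc1ccccc1
A5 | alternative 2 | 4-iodo-3-methoxyphenyl 2,4-dimethoxy-6-pentylbenzoate | CCCCCc1cc(OC)cc(OC)c1C(=O)Oc1ccc(I)c(OC)c1
A6 | alternative 2 | 1-iodoheptane | CCCCCCCI
A7 | alternative 2 | tert-butyl acrylate | C=CC(=O)OC(C)(C)C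
A8 | alternative 2 | norbornene (bicyclo[2.2.1]hept-2-ene) | C1=CC2CCC1C2
A9 | alternative 2 | tert-butyl (E)-3-[4-(2,4-dimethoxy-6-pentylbenzoyloxy)-2-heptyl-6-methoxyphenyl]acrylate | CCCCCCCc1cc(OC(=O)c2c(CCCCC)cc(OC)cc2OC)cc(OC)c1/C=C/C(=O)OC(C)(C)C
A10 | alternative 3 | 6-(2,4-dioxononyl)-2,2-dimethyl-4H-1,3-dioxin-4-one | CCCCCC(=O)CC(=O)CC1=CC(=O)OC(C)(C)O1
A11 | alternative 3 | 3,5,7-trioxododec-1-en-1-one (acylketene) | CCCCCC(=O)CC(=O)CC(=O)C=C=O
A12 | alternative 3 | benzyl 2-heptyl-6-methoxy-4-(3,5,7-trioxododecanoyloxy)benzoate | CCCCCC(=O)CC(=O)CC(=O)CC(=O)Oc1cc(CCCCCCC)c(C(=O)OCc2ccccc2)c(OC)c1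
A13 | alternative 3 | benzyl 4-(2,4-dihydroxy-6-pentylbenzoyloxy)-2-heptyl-6-methoxybenzoate | CCCCCCCc1cc(OC(=O)c2c(CCCCC)cc(O)cc2O)cc(OC)c1C(=O)OCc1ccccc1
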